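- I began in a one-step world, where electrophile plus nucleophile gives product, and with its clock. Here the nucleophile is charged as its protonated form, and free base must release it.

electrophile 0.50 M; protonated nucleophile 2.50 equiv; time 10 d

* the equivalents of free base at which the part of the electrophile that has reacted at 10 d is just 70 %

- for acid set free the idle adduct is counted in
- the amount of free base is what is sought; it is there from the start
- what has gone from electrophile into another species counts as reacted, even if it can come back
- run time (flask): 10 d

    electrophile + nucleophile → acid set free + product (k1 = 0.0032 L mol⁻¹ min⁻¹)
    nucleophile + acid set free ⇌ protonated nucleophile, settled at all times (K2 = 12000 L mol⁻¹)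
    acid set free + free base ⇌ salt of the base, settled at all times (K3 = 67000 L mol⁻¹)
    electrophile + acid set free ⇌ idle adduct, settled at all times (K4 = 1.1 L mol⁻¹)

- With the electrophile as charged, the nucleophile had a half-life by step 1 alone of 0.301 d, far shorter than the run. I therefore reckoned the part reacted from a proton balance, not from the clock.
- One turnover removed one nucleophile and freed one acid, which protonated a second nucleophile unless free base took it. So the base bill, two equiv of free base per part of electrophile turned over, came to 1.40 equiv at the part wanted.
- The weak link was that bill's neglect of acid held elsewhere. Past the base's capacity, I let each late turnover add two acids to free acid and adduct, with nucleophile held by the protonation balance. For the end of the run this reckoning gave free acid of 0.0844 of the charge.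
- Each idle adduct saved 3 on the bill: it counts as reacted, which spares one turnover costing two, and it holds one acid. I committed to 1.27 equiv.
- The forecast said 1.3 equiv, slightly above mine, with “the small free-acid and adduct pools trimming this”.
- The simulation gave 1.30 equiv.

- In that flask, the conversion had done half of its turnover up to 10 d by 0.235 d, and 65.1 % of the electrophile was used at 2.50 d. At 5.00 d, 0.0717 % of the charged free base was still free and 67.6 % was used, rising to 74.4 % at 30.0 d. The need lay 0.103 equiv under the bill; keeping that slack, I reckoned 86.4 % for the flask with a quarter more free base, and its simulated run reached 83.5 %.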